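**Target (36): synthesis design built on an epoxonium oxa/carbacyclization cascade**

Locants used throughout: the oxepane–cyclohexane half is numbered as a 1-benzoxepine (O1, C2 … C9a; ring A = oxepane, ring B = cyclohexane). The decalin half is numbered as a naphthalene with primes (C1′ … C8a′; ring C = cyclohexene carrying the hydroperoxide, ring D = cyclohexane carrying the gem-dimethyl group). The bridge carbons are Ca (on C6) and Cb (on C5′).

## The problem

The target is two C15 bicycles joined by a CH2–CH2 bridge: a trans-fused oxepane–cyclohexane (rings A/B) and a cis-fused decalin (rings C/D). Five of the nine stereocentres (C3, C5a, C6, C7, C9a) sit on the A/B bicycle and four (C1′, C4a′, C8a′, C7′) on the decalin. The flexible bridge prevents either cluster from controlling the other, so each half needs its own source of absolute configuration. Both tertiary carbinols (C7 and C1′) have an axial methyl group and an equatorial hydroxyl next to a 1,3-related axial carbon. Methyl addition to the corresponding ketones would therefore give the wrong epimers, and the carbinols must come from exocyclic methylenes by equatorial epoxidation and hydride opening. The secondary allylic hydroperoxide at C7′, flanked by the tetrasubstituted C5′=C6′ alkene, will not survive carbanions, hydrides, phosphines, reducing metals or acid, so it must be introduced last. The enabling feature is in rings A/B: O1 lies between the CMe2 carbon C2 and the ring-fusion carbon C9a, and C5a (angular methyl) is bonded to the bridge-bearing C6. This is the folding pattern of an all-E 1,5-diepoxide ending in an alkene, so both rings and four stereocentres can arise in one operation from a geranyl-derived chain. For the decalin, the gem-dimethyl carbon next to the ring fusion points to 4,4-dimethylcyclohex-2-en-1-one as ring D and a cis-selective cycloaddition for ring C.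

## Retrosynthesis

**C7′–O bond.** The hydroperoxide of 36 is removed first, since nothing else in the route tolerates it. An ene reaction with singlet oxygen leads back to the hydrocarbon alkene 35, in which the alkene sits at C6′=C7′ and C5′ carries a hydrogen. The forward step must put oxygen on C7′ on the face of the ring D bonds and take the C5′ hydrogen from that face. The neighbouring option, displacement of an activated C7′ alcohol by a peroxide nucleophile, is kept as the fallback.

**C5′–H bond.** Alkene 35 is traced to the allylic alcohol 32 (C5′=C6′ alkene, C7′–OH on the face of the ring-fusion hydrogens) by a reductive allylic transposition. This trades the C5′ stereocentre, which no reagent could address directly, for a carbinol centre that a ring-controlled oxidation can set. The forward reaction must invert at C7′ and deliver hydrogen suprafacially to C5′.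

**Ca–Cb bond.** Alcohol 32 comes, through silyl ether 31, epoxide 30 and sulfone 29, from the union of sulfone 16 with allylic bromide 28. This cut divides the C30 skeleton into two C15 halves of similar complexity and uses an unhindered primary allylic electrophile. Cutting C6–Ca or Cb–C5′ would instead require bond formation at a ring carbon flanked by quaternary centres. The forward step asks for alkylation of an α-sulfonyl carbanion beside two alkoxides, then reductive desulfonylation.

**Ring C of bromide 28.** The bromide is simplified through carbinol 27, methylene ketone 26 and silyloxy ketone 23 to the Diels–Alder adduct 20, and from there to diene 18 and enone 19. The cycloaddition is preferred over stepwise annulation because it guarantees the cis ring fusion and because its regiochemistry is useful twice. The enol ether of 20 points toward C7′, so oxidation places oxygen there, and afterwards C5′ is the only enolizable methylene for the one-carbon extension. The C1′ carbinol is carried as a spiro-epoxide until after the coupling.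

**Sulfone 16.** This is the triol 14 with its primary hydroxyl exchanged for a sulfone (via sulfide 15). Triol 14 comes from the cascade product 11 by epoxidation (12), hydride opening (13) and desilylation. These changes add no skeletal bonds.

**O1–C2 and C5a–C6 bonds (key step).** Bicycle 11 is opened to the acyclic diepoxy allylsilane 9. No other cut removes two rings and reduces the stereochemical problem to two reagent-controlled epoxidations and one alkene geometry. Cutting only the oxepane C–O bond would leave a substituted cyclohexane with three contiguous stereocentres to be made separately. The forward reaction must open both epoxides at their tertiary carbons and close ring B through a chair.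

**Chain of 9.** Silyl ether 9 goes back through alcohol 8, ester 7, diepoxide 5, enol triflate 4 and keto ester 3 to methyl acetoacetate 1, geranyl bromide 2 and the silylmethyl nucleophile 6. The Z-enol triflate fixes the alkene geometry; the two epoxides are set by one asymmetric epoxidation.

## Roads not taken

**Alternative 1:** This road cuts the C1′–C8a′ bond of ring D. SmI2 with HMPA would reduce the methyl ketone of aryl ketone A1 to a ketyl that adds to the ortho carbon of the resorcinol ether, giving the bis(enol ether) A2.
- Merits: one step makes ring D together with the tertiary carbinol. Ring C emerges as a masked 2-methylcyclohexane-1,3-dione, the ideal oxidation pattern for attaching the bridge by addition to a vinylogous ester and arriving directly at a C7′ enone. A1 is only a few steps from 2,6-dimethoxytoluene.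
- Weak points: A1 is achiral and enantioselective ketyl–arene additions are not dependable. C4a′ is set only later, by protonation next to the gem-dimethyl carbon during enol ether hydrolysis, where cis versus trans is under thermodynamic control. The hydroxyl/8a′-H relationship is not secured by any element of the substrate.
- Comparison: as an entry to the decalin, A2 is shorter than the seven steps spent here on bromide 28 and better matched to the C7′ oxidation level. Against this the chosen plan sets catalyst control of absolute configuration in both halves, and a key step that solves the half with the medium ring and five stereocentres, which Alternative 1 leaves untouched.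

**Alternative 2:** This road cuts C4a′–C8a′ and C7′–C8′ in an intramolecular Diels–Alder reaction of triene A3, giving the cis-fused ketone A4.
- Merits: ring C is formed with the C5′ oxymethyl arm, the C6′ methyl, the C7′ oxygen and the cis fusion all in place. A4 is two or three steps from a bromide equivalent to 28, so from ring closure onward it is better than the present decalin sequence.
- Weak points: A3 needs two defined alkene geometries and combines a silyl dienol ether with a vinyl ketone, a pair prone to Mukaiyama–Michael and polymerization pathways. It is achiral, so enantiocontrol and the endo/exo ratio (cis versus trans ring fusion) rest on an external catalyst. C1′ is still a ketone, and methyl addition would occur equatorially, so the methylenation/epoxidation/hydride sequence is needed anyway.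
- Comparison: the chosen plan sets against it an intermolecular cycloaddition of two simple components whose regiochemistry is exploited twice. The comparison is otherwise the same as for Alternative 1: the oxepane half remains unsolved.

**Alternative 3:** This road addresses rings A/B. Irradiation of furanone A5 joins C9a to C5a and C4 to C5 in a [2+2] photocycloaddition, giving the cyclobutane A6; cleavage of the C4–C9a bond then expands the furanone to the oxepan-3-one.
- Merits: the C6 and C7 centres are in place before ring closure and steer the facial selectivity. The tether enforces the regiochemistry. The C3 ketone allows the carbinol configuration to be adjusted by reduction. No Lewis-acid cascade with competing epoxide openings is involved, and the C7 carbinol does not cost two later steps as it does here (steps 8 and 9).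
- Weak points: A5 contains two contiguous stereocentres, one a tertiary ether, that must be built in an acyclic setting, so the hardest stereochemical task is moved into the precursor. After the photoreaction the correct cyclobutane bond must be cleaved reductively. The C9a hydrogen is then introduced by protonation, which does not guarantee the trans fusion, and the C3 ketone must be reduced to the (S)-alcohol.
- Comparison: the chosen plan reaches bicycle 11 in seven steps from geranyl bromide, with C3, C5a and C9a fixed by reagent-controlled epoxidation and stereospecific opening and C6 by alkene geometry. That brevity and predictability are what it sets against the greater robustness of the individual steps in Alternative 3.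

Key step: step 7

Assumption: the sense of induction of the oxazaborolidinium catalyst in step 14 is taken from its behaviour with unsubstituted cyclohex-2-en-1-one; if the 4,4-dimethyl enone responds in the opposite sense, the enantiomeric catalyst is used.

## Route

Step 1
Reactants: 1 methyl acetoacetate; 2 geranyl bromide
Product: 3 methyl (6E)-7,11-dimethyl-3-oxododeca-6,10-dienoate
Conditions: NaH, THF, 0 °C; n-BuLi, 0 °C; then 2, 0 °C → rt
Reagents that add atoms: none
Why: Weiler dianion alkylation: the γ-carbanion of the acetoacetate dianion is the more nucleophilic site and displaces the allylic bromide by SN2 without disturbing the two trisubstituted alkenes.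

Step 2
Reactants: 3 methyl (6E)-7,11-dimethyl-3-oxododeca-6,10-dienoate
Product: 4 methyl (2Z,6E)-7,11-dimethyl-3-(trifluoromethylsulfonyloxy)dodeca-2,6,10-trienoate
Conditions: Tf2O, aq. LiOH, toluene, 5 °C
Reagents that add atoms: trifluoromethanesulfonic anhydride, O=S(=O)(OS(=O)(=O)C(F)(F)F)C(F)(F)F
Why: Enol triflation of a β-keto ester through its lithium chelate gives the Z-enol triflate; this geometry later places the silylmethyl group cis to the oxygenated arm.

Step 3
Reactants: 4 methyl (2Z,6E)-7,11-dimethyl-3-(trifluoromethylsulfonyloxy)dodeca-2,6,10-trienoate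
Product: 5 methyl (2Z)-5-[(2S,3S)-3-{2-[(2S)-3,3-dimethyloxiran-2-yl]ethyl}-3-methyloxiran-2-yl]-3-(trifluoromethylsulfonyloxy)pent-2-enoate
Conditions: L-fructose-derived Shi ketone (30 mol%), KHSO5 (as 2KHSO5·KHSO4·K2SO4), K2CO3, Bu4NHSO4, Na2B4O7 buffer pH 10.5, MeCN–CH2(OMe)2–H2O, 0 °C
Reagents that add atoms: potassium peroxymonosulfate, [K+].[O-]S(=O)(=O)OO
Why: Shi asymmetric epoxidation: the chiral dioxirane epoxidizes both electron-rich trisubstituted E-alkenes through the spiro transition state and leaves the electron-poor enol triflate alkene alone. Each alkene is controlled independently by the catalyst, and the L-fructose-derived ketone gives the (S,S) and (S) epoxides.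

Step 4
Reactants: 5 methyl (2Z)-5-[(2S,3S)-3-{2-[(2S)-3,3-dimethyloxiran-2-yl]ethyl}-3-methyloxiran-2-yl]-3-(trifluoromethylsulfonyloxy)pent-2-enoate; 6 (trimethylsilyl)methyllithium
Product: 7 methyl (2Z)-5-[(2S,3S)-3-{2-[(2S)-3,3-dimethyloxiran-2-yl]ethyl}-3-methyloxiran-2-yl]-3-[(trimethylsilyl)methyl]pent-2-enoate
Conditions: 6 (2 equiv), CuI (1 equiv), THF, −78 → −40 °C; then 5, −78 °C
Reagents that add atoms: none
Why: Cuprate substitution of a β-(triflyloxy)enoate (addition–elimination) proceeds with retention of alkene geometry and is faster than opening of trisubstituted epoxides at low temperature.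

Step 5
Reactants: 7 methyl (2Z)-5-[(2S,3S)-3-{2-[(2S)-3,3-dimethyloxiran-2-yl]ethyl}-3-methyloxiran-2-yl]-3-[(trimethylsilyl)methyl]pent-2-enoate
Product: 8 (2Z)-5-[(2S,3S)-3-{2-[(2S)-3,3-dimethyloxiran-2-yl]ethyl}-3-methyloxiran-2-yl]-3-[(trimethylsilyl)methyl]pent-2-en-1-ol
Conditions: i-Bu2AlH, CH2Cl2, −78 °C
Reagents that add atoms: none
Why: 1,2-Reduction of the enoate by the aluminium hydride at −78 °C; the epoxides and the allylsilane are inert under these conditions.

Step 6
Reactants: 8 (2Z)-5-[(2S,3S)-3-{2-[(2S)-3,3-dimethyloxiran-2-yl]ethyl}-3-methyloxiran-2-yl]-3-[(trimethylsilyl)methyl]pent-2-en-1-ol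
Product: 9 tert-butyldiphenylsilyl ether of alcohol 8 (diepoxy allylsilane)
Conditions: t-BuPh2SiCl, imidazole, DMF, 0 °C → rt
Reagents that add atoms: tert-butyl(chloro)diphenylsilane, CC(C)(C)[Si](Cl)(c1ccccc1)c1ccccc1
Why: Standard silylation of a primary allylic alcohol; the bulky silyl ether is a poor Lewis base and will not compete with the epoxides for the silyl triflate in step 7.

Step 7
Reactants: 9 tert-butyldiphenylsilyl ether of alcohol 8 (diepoxy allylsilane)
Product: 11 tert-butyldiphenylsilyl ether of trans-fused (3S)-6-(hydroxymethyl)-2,2,5a-trimethyl-7-methylidenedecahydro-1-benzoxepin-3-ol, via trimethylsilyl ether 10 (not isolated)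
Conditions: Me3SiOTf (1.2 equiv), 2,6-di-tert-butyl-4-methylpyridine, CH2Cl2, −78 °C; then 1 M HCl, THF, 0 °C
Reagents that add atoms: none
Why: Me3SiOTf silylates the less hindered terminal epoxide, whose tertiary C–O bond is opened by the oxygen of the neighbouring epoxide to give a bicyclic epoxonium ion; the allylsilane then attacks the tertiary carbon of that ion and silicon is lost, leaving the exocyclic methylene and the C3 silyl ether 10, which the acidic work-up cleaves. The closest known reaction type is the Lewis-acid polyepoxide oxa/carbacyclization terminated by allyl- or propargylsilanes, which gives trans-fused oxepane–cyclohexanes. Ring A closes by 7-endo opening of the terminal epoxide at C2 (O1–C2 bond). Ring B closes by a 6-endo attack (with respect to the alkene) of the allylsilane carbon on C5a, anti to the departing oxygen, through a chair. C3 and C9a keep the configuration of the (S)-epoxide carbons because their C–O bonds are never broken. C5a is inverted, so the trans epoxide becomes the trans ring fusion with an axial methyl group. C6 is set by the Z-alkene geometry, which puts the CH2OSi arm equatorial in the chair and cis to the angular methyl. The step needs endo opening twice, which the tertiary epoxide termini secure by Markovnikov-type ionization, and freedom from protodesilylation, which the hindered pyridine base secures.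

Step 8
Reactants: 11 tert-butyldiphenylsilyl ether of trans-fused (3S)-6-(hydroxymethyl)-2,2,5a-trimethyl-7-methylidenedecahydro-1-benzoxepin-3-ol
Product: 12 7-spiro-epoxide of 11 (epoxide oxygen equatorial and trans to the 5a-methyl)
Conditions: mCPBA, NaHCO3, CH2Cl2, 0 °C
Reagents that add atoms: 3-chloroperoxybenzoic acid, OOC(=O)c1cccc(Cl)c1
Why: Prilezhaev epoxidation of the 1,1-disubstituted alkene; the axial 5a-methyl group blocks the axial face, so the peracid approaches equatorially and the new C7–O bond is equatorial.

Step 9
Reactants: 12 7-spiro-epoxide of 11 (epoxide oxygen equatorial and trans to the 5a-methyl)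
Product: 13 6-[(tert-butyldiphenylsilyloxy)methyl]-2,2,5a,7-tetramethyldecahydro-1-benzoxepine-3,7-diol (7-methyl axial; 7-hydroxyl equatorial)
Conditions: LiAlH4, THF, 0 °C → rt
Reagents that add atoms: none
Why: Hydride opens the spiro-epoxide by SN2 at its CH2 terminus; that carbon becomes the axial C7 methyl and the equatorial tertiary hydroxyl keeps the configuration set in step 8.

Step 10
Reactants: 13 6-[(tert-butyldiphenylsilyloxy)methyl]-2,2,5a,7-tetramethyldecahydro-1-benzoxepine-3,7-diol
Product: 14 6-(hydroxymethyl)-2,2,5a,7-tetramethyldecahydro-1-benzoxepine-3,7-diol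
Conditions: Bu4NF, THF, rt
Reagents that add atoms: none
Why: Fluoride-mediated cleavage of the silyl ether.

Step 11
Reactants: 14 6-(hydroxymethyl)-2,2,5a,7-tetramethyldecahydro-1-benzoxepine-3,7-diol
Product: 15 2,2,5a,7-tetramethyl-6-[(phenylsulfanyl)methyl]decahydro-1-benzoxepine-3,7-diol
Conditions: PhSSPh, Bu3P, pyridine, rt → 50 °C
Reagents that add atoms: diphenyl disulfide, c1ccc(SSc2ccccc2)cc1
Why: Hata thioetherification (Mitsunobu-type): only the primary hydroxyl forms the alkoxyphosphonium ion and is displaced by thiolate; the hindered secondary and the tertiary hydroxyls do not react.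

Step 12
Reactants: 15 2,2,5a,7-tetramethyl-6-[(phenylsulfanyl)methyl]decahydro-1-benzoxepine-3,7-diol
Product: 16 2,2,5a,7-tetramethyl-6-[(phenylsulfonyl)methyl]decahydro-1-benzoxepine-3,7-diol
Conditions: (NH4)6Mo7O24·4H2O (cat.), 30% H2O2, EtOH, 0 °C → rt
Reagents that add atoms: hydrogen peroxide, OO
Why: Molybdate-catalysed peroxide oxidation of sulfide to sulfone; no alkene remains to compete.

Step 13
Reactants: 17 methyl vinyl ketone
Product: 18 2-(triisopropylsilyloxy)buta-1,3-diene
Conditions: i-Pr3SiOTf, Et3N, Et2O, 0 °C
Reagents that add atoms: triisopropylsilyl trifluoromethanesulfonate, CC(C)[Si](OS(=O)(=O)C(F)(F)F)(C(C)C)C(C)C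
Why: Soft enolization of the enone with silyl triflate and amine gives the cross-conjugated 2-silyloxydiene.

Step 14
Reactants: 18 2-(triisopropylsilyloxy)buta-1,3-diene; 19 4,4-dimethylcyclohex-2-en-1-one
Product: 20 cis-fused 4,4-dimethyl-6-(triisopropylsilyloxy)-3,4,4a,5,8,8a-hexahydronaphthalen-1(2H)-one
Conditions: (S)-diphenylprolinol-derived o-tolyl oxazaborolidinium triflimide (20 mol%), CH2Cl2, −40 → 0 °C
Reagents that add atoms: none
Why: Catalytic enantioselective Diels–Alder reaction of a cyclic enone with a 2-silyloxydiene under chiral oxazaborolidinium activation. Suprafacial addition makes the ring fusion cis, and the catalyst selects the enone face and so sets C4a and C8a. The diene CH2 next to the silyloxy carbon bonds to the enone β-carbon, which places the enol ether toward C7.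

Step 15
Reactants: 20 cis-fused 4,4-dimethyl-6-(triisopropylsilyloxy)-3,4,4a,5,8,8a-hexahydronaphthalen-1(2H)-one
Product: 21 1-methylidene analogue of 20 (C1=CH2 in place of C1=O)
Conditions: Cp2TiMe2, toluene, 70 °C, dark
Reagents that add atoms: dimethyltitanocene, C[Ti](C)(C1C=CC=C1)C1C=CC=C1
Why: Petasis methylenation: the non-basic titanium methylidene converts the hindered, epimerizable ketone to the alkene without enolization at C8a and does not react with the silyl enol ether.

Step 16
Reactants: 21 1-methylidene analogue of 20
Product: 23 cis-fused 4,4-dimethyl-7-(triisopropylsilyloxy)octahydrospiro[naphthalene-1,2′-oxiran]-6-one (7-oxygen on the face of the ring-fusion hydrogens; epoxide oxygen equatorial), via silyloxy ketone 22 (not isolated)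
Conditions: mCPBA (2.3 equiv), NaHCO3, CH2Cl2, −10 °C → rt
Reagents that add atoms: 3-chloroperoxybenzoic acid, OOC(=O)c1cccc(Cl)c1
Why: Rubottom oxidation and Prilezhaev epoxidation in one flask. The enol ether reacts first, from the face of the ring-fusion hydrogens because the other face carries both ring D bonds, and silyl migration gives the α-silyloxy ketone. The exocyclic alkene then reacts from its equatorial side, the axial side being blocked by the axial C5 methylene, so the epoxide oxygen is equatorial.

Step 17
Reactants: 23 cis-fused 4,4-dimethyl-7-(triisopropylsilyloxy)octahydrospiro[naphthalene-1,2′-oxiran]-6-one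
Product: 26 5-methylidene derivative of ketone 23, via Mannich base 24 (not isolated), via ammonium iodide 25 (not isolated)
Conditions: LiN(SiMe3)2, THF, −78 °C; Me2N=CH2+ I−, −78 → 0 °C; then MeI, CH2Cl2, rt; then aq. NaHCO3
Reagents that add atoms: N,N-dimethylmethyleneiminium iodide, C=[N+](C)C.[I-]
Why: Kinetic enolization can only go toward C5 because C7 is tertiary and oxygenated; Mannich alkylation with the iminium salt, quaternization and E1cB elimination give the α-methylene ketone.

Step 18
Reactants: 26 5-methylidene derivative of ketone 23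
Product: 27 6-methyl-5-methylidene-7-(triisopropylsilyloxy) tertiary alcohol (C6 carbinol; spiro-epoxide retained)
Conditions: MeLi, CeCl3, THF, −78 °C
Reagents that add atoms: methyllithium, [Li]C
Why: Organocerium 1,2-addition to a hindered, enolizable enone carbonyl; the configuration of the new carbinol carbon is erased in step 19.

Step 19
Reactants: 27 6-methyl-5-methylidene-7-(triisopropylsilyloxy) tertiary alcohol
Product: 28 cis-fused 5-(bromomethyl)-4,4,6-trimethyl-7-(triisopropylsilyloxy)-3,4,4a,7,8,8a-hexahydro-2H-spiro[naphthalene-1,2′-oxirane]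
Conditions: CBr4, PPh3, 2,6-lutidine, CH2Cl2, −30 → 0 °C
Reagents that add atoms: carbon tetrabromide, BrC(Br)(Br)Br
Why: Appel bromination with allylic transposition: the tertiary alkoxyphosphonium ion ionizes to the allyl cation and bromide adds at the primary terminus, giving the tetrasubstituted ring alkene, which has no E/Z isomers. The neutral conditions spare the epoxide and the silyl ether.

Step 20
Reactants: 16 2,2,5a,7-tetramethyl-6-[(phenylsulfonyl)methyl]decahydro-1-benzoxepine-3,7-diol; 28 cis-fused allylic bromide
Product: 29 coupled sulfone (Ca bearing PhSO2 and bonded to Cb; epimers at Ca)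
Conditions: 16, n-BuLi (3.1 equiv), THF–HMPA, −78 °C; then 28, −78 → −20 °C
Reagents that add atoms: none
Why: SN2 alkylation of an α-sulfonyl carbanion, generated beside two lithium alkoxides, with a primary allylic bromide; the alkoxides are far less nucleophilic under these conditions.

Step 21
Reactants: 29 coupled sulfone
Product: 30 desulfonylated coupling product (CH2–CH2 bridge; 7′-silyl ether; 1′-spiro-epoxide)
Conditions: Na(Hg) (6%), Na2HPO4, MeOH–THF, −20 °C
Reagents that add atoms: none
Why: Reductive desulfonylation by electron transfer from sodium amalgam; there is no β-leaving group, so Julia-type elimination cannot occur.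

Step 22
Reactants: 30 desulfonylated coupling product
Product: 31 7′-O-triisopropylsilyl ether of tetraol 32
Conditions: LiAlH4, THF, 0 °C → rt
Reagents that add atoms: none
Why: Hydride opening of the spiro-epoxide at CH2 gives the axial C1′ methyl and the equatorial tertiary hydroxyl, the same tactic as in step 9.

Step 23
Reactants: 31 7′-O-triisopropylsilyl ether of tetraol 32
Product: 32 allylic alcohol (7′-hydroxyl on the face of the ring-fusion hydrogens; C5′=C6′ alkene)
Conditions: Bu4NF, THF, rt → 40 °C
Reagents that add atoms: none
Why: Fluoride-mediated cleavage of the secondary silyl ether.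

Step 24
Reactants: 32 allylic alcohol
Product: 35 transposed alkene (C6′=C7′; 5′-H on the face of the ring D bonds), via sulfonylhydrazide 33 (not isolated), via allylic diazene 34 (not isolated)
Conditions: 2-O2NC6H4SO2NHNH2, PPh3, EtO2CN=NCO2Et, N-methylmorpholine, −30 °C → rt
Reagents that add atoms: none
Why: Myers reductive 1,3-transposition: Mitsunobu displacement of the allylic hydroxyl by the sulfonylhydrazide with inversion, loss of sulfinate, and suprafacial retro-ene loss of N2 from the allylic diazene. Hydrogen is delivered to C5′ on the face opposite to the original hydroxyl and the alkene moves to C6′=C7′.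

Step 25
Reactants: 35 transposed alkene
Product: 36 target
Conditions: O2, hν (visible), tetraphenylporphyrin (cat.), CH2Cl2, −20 °C
Reagents that add atoms: dioxygen, O=O
Why: Schenck ene reaction of singlet oxygen: oxygen bonds to C7′ and the C5′ hydrogen is removed on the same face, so the hydroperoxide arrives on the face where step 24 placed that hydrogen and the tetrasubstituted C5′=C6′ alkene is restored. The selectivity required is abstraction of the ring C5′–H in preference to the methyl and C8′ hydrogens.

## Compound list

1 | methyl acetoacetate | CC(=O)CC(=O)OC | starting material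
2 | geranyl bromide, (2E)-1-bromo-3,7-dimethylocta-2,6-diene | CC(C)=CCC/C(C)=C/CBr | starting material
3 | methyl (6E)-7,11-dimethyl-3-oxododeca-6,10-dienoate | COC(=O)CC(=O)CC/C=C(C)/CCC=C(C)C | intermediate
4 | methyl (2Z,6E)-7,11-dimethyl-3-(trifluoromethylsulfonyloxy)dodeca-2,6,10-trienoate | COC(=O)/C=C(\OS(=O)(=O)C(F)(F)F)CC/C=C(C)/CCC=C(C)C | intermediate
5 | methyl (2Z)-5-[(2S,3S)-3-{2-[(2S)-3,3-dimethyloxiran-2-yl]ethyl}-3-methyloxiran-2-yl]-3-(trifluoromethylsulfonyloxy)pent-2-enoate | COC(=O)/C=C(\OS(=O)(=O)C(F)(F)F)CC[C@@H]1O[C@@]1(C)CC[C@@H]1OC1(C)C | intermediate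
6 | (trimethylsilyl)methyllithium | [Li]C[Si](C)(C)C | starting material
7 | methyl (2Z)-5-[(2S,3S)-3-{2-[(2S)-3,3-dimethyloxiran-2-yl]ethyl}-3-methyloxiran-2-yl]-3-[(trimethylsilyl)methyl]pent-2-enoate | COC(=O)/C=C(\C[Si](C)(C)C)CC[C@@H]1O[C@@]1(C)CC[C@@H]1OC1(C)C | intermediate
8 | (2Z)-5-[(2S,3S)-3-{2-[(2S)-3,3-dimethyloxiran-2-yl]ethyl}-3-methyloxiran-2-yl]-3-[(trimethylsilyl)methyl]pent-2-en-1-ol | OC/C=C(\C[Si](C)(C)C)CC[C@@H]1O[C@@]1(C)CC[C@@H]1OC1(C)C | intermediate
9 | tert-butyldiphenylsilyl ether of 8 (silylmethyl group cis to the CH2OSi arm; all three epoxide carbons S) | CC(C)(C)[Si](c1ccccc1)(c1ccccc1)OC/C=C(\C[Si](C)(C)C)/CC[C@@H]2O[C@@]2(C)CC[C@@H]3OC3(C)C | intermediate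
10 | 3-O-trimethylsilyl ether of 11 | CC(C)(C)[Si](c1ccccc1)(c1ccccc1)OC[C@H]2[C@]3(C)CC[C@H](O[Si](C)(C)C)C(C)(C)O[C@H]3CCC2=C | intermediate
11 | trans-fused (3S)-6-[(tert-butyldiphenylsilyloxy)methyl]-2,2,5a-trimethyl-7-methylidenedecahydro-1-benzoxepin-3-ol (9a-H trans to the 5a-methyl; 6-arm equatorial and cis to the 5a-methyl) | CC(C)(C)[Si](c1ccccc1)(c1ccccc1)OC[C@H]2[C@]3(C)CC[C@H](O)C(C)(C)O[C@H]3CCC2=C | intermediate
12 | 7-spiro-epoxide of 11 (epoxide oxygen equatorial, trans to the 5a-methyl; epoxide CH2 axial) | CC(C)(C)[Si](c1ccccc1)(c1ccccc1)OC[C@H]2[C@]3(C)CC[C@H](O)C(C)(C)O[C@H]3CC[C@]2(C4)O4 | intermediate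
13 | 6-[(tert-butyldiphenylsilyloxy)methyl]-2,2,5a,7-tetramethyldecahydro-1-benzoxepine-3,7-diol (7-methyl axial, cis to the 5a-methyl; 7-OH equatorial) | CC(C)(C)[Si](c1ccccc1)(c1ccccc1)OC[C@H]2[C@]3(C)CC[C@H](O)C(C)(C)O[C@H]3CC[C@]2(C)O | intermediate
14 | 6-(hydroxymethyl)-2,2,5a,7-tetramethyldecahydro-1-benzoxepine-3,7-diol (configuration as in 13) | OC[C@H]2[C@]3(C)CC[C@H](O)C(C)(C)O[C@H]3CC[C@]2(C)O | intermediate
15 | 2,2,5a,7-tetramethyl-6-[(phenylsulfanyl)methyl]decahydro-1-benzoxepine-3,7-diol | c1ccccc1SC[C@H]2[C@]3(C)CC[C@H](O)C(C)(C)O[C@H]3CC[C@]2(C)O | intermediate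
16 | 2,2,5a,7-tetramethyl-6-[(phenylsulfonyl)methyl]decahydro-1-benzoxepine-3,7-diol | O=S(=O)(c1ccccc1)C[C@H]2[C@]3(C)CC[C@H](O)C(C)(C)O[C@H]3CC[C@]2(C)O | intermediate
17 | methyl vinyl ketone (but-3-en-2-one) | CC(=O)C=C | starting material
18 | 2-(triisopropylsilyloxy)buta-1,3-diene | C=CC(=C)O[Si](C(C)C)(C(C)C)C(C)C | intermediate
19 | 4,4-dimethylcyclohex-2-en-1-one | CC1(C)CCC(=O)C=C1 | starting material
20 | cis-fused 4,4-dimethyl-6-(triisopropylsilyloxy)-3,4,4a,5,8,8a-hexahydronaphthalen-1(2H)-one (4a-H and 8a-H on the same face) | CC(C)[Si](C(C)C)(C(C)C)OC=1C[C@@H]2[C@H](CC=1)C(=O)CCC2(C)C | intermediate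
21 | 1-methylidene analogue of 20 (locants of 20) | CC(C)[Si](C(C)C)(C(C)C)OC=1C[C@@H]2[C@H](CC=1)C(=C)CCC2(C)C | intermediate
22 | cis-fused 4,4-dimethyl-1-methylidene-7-(triisopropylsilyloxy)octahydronaphthalen-6-one (7-oxygen on the face of the ring-fusion hydrogens) | O=C1C[C@@H]2[C@H](C[C@@H]1O[Si](C(C)C)(C(C)C)C(C)C)C(=C)CCC2(C)C | intermediate
23 | 1-spiro-epoxide of 22 (epoxide oxygen equatorial, on the side of 8a-H) | O=C1C[C@@H]2[C@H](C[C@@H]1O[Si](C(C)C)(C(C)C)C(C)C)[C@@](C3)(O3)CCC2(C)C | intermediate
24 | 5-[(dimethylamino)methyl] derivative of 23 (epimers at C5) | O=C1C(CN(C)C)[C@@H]2[C@H](C[C@@H]1O[Si](C(C)C)(C(C)C)C(C)C)[C@@](C3)(O3)CCC2(C)C | intermediate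
25 | trimethylammonium iodide of 24 | O=C1C(C[N+](C)(C)C)[C@@H]2[C@H](C[C@@H]1O[Si](C(C)C)(C(C)C)C(C)C)[C@@](C3)(O3)CCC2(C)C.[I-] | intermediate
26 | 5-methylidene derivative of 23 | O=C1C(=C)[C@@H]2[C@H](C[C@@H]1O[Si](C(C)C)(C(C)C)C(C)C)[C@@](C3)(O3)CCC2(C)C | intermediate
27 | 6-methyl-5-methylidene-7-(triisopropylsilyloxy) C6 tertiary alcohol from 26 (C6 configuration not defined) | CC1(O)C(=C)[C@@H]2[C@H](C[C@@H]1O[Si](C(C)C)(C(C)C)C(C)C)[C@@](C3)(O3)CCC2(C)C | intermediate
28 | cis-fused 5-(bromomethyl)-4,4,6-trimethyl-7-(triisopropylsilyloxy)-3,4,4a,7,8,8a-hexahydro-2H-spiro[naphthalene-1,2′-oxirane] | CC1=C(CBr)[C@@H]2[C@H](C[C@@H]1O[Si](C(C)C)(C(C)C)C(C)C)[C@@](C3)(O3)CCC2(C)C | intermediate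
29 | coupled sulfone: benzoxepinediol half of 16 joined through Ca(SO2Ph)–Cb to C5′ of the decalin half of 28 (epimers at Ca) | CC1=C(CC([C@H]2[C@]3(C)CC[C@H](O)C(C)(C)O[C@H]3CC[C@]2(C)O)S(=O)(=O)c4ccccc4)[C@@H]2[C@H](C[C@@H]1O[Si](C(C)C)(C(C)C)C(C)C)[C@@](C3)(O3)CCC2(C)C | intermediate
30 | desulfonylated coupling product (CH2–CH2 bridge; 7′-OSi(i-Pr)3; 1′-spiro-epoxide) | CC1=C(CC[C@H]2[C@]3(C)CC[C@H](O)C(C)(C)O[C@H]3CC[C@]2(C)O)[C@@H]2[C@H](C[C@@H]1O[Si](C(C)C)(C(C)C)C(C)C)[C@@](C3)(O3)CCC2(C)C | intermediate
31 | 7′-O-triisopropylsilyl ether of 32 (1′-methyl axial; 1′-OH equatorial) | CC1=C(CC[C@H]2[C@]3(C)CC[C@H](O)C(C)(C)O[C@H]3CC[C@]2(C)O)[C@@H]2[C@H](C[C@@H]1O[Si](C(C)C)(C(C)C)C(C)C)[C@@](C)(O)CCC2(C)C | intermediate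
32 | allylic alcohol: 7′-OH in place of 7′-OOH and with the opposite configuration at C7′ (OH on the face of the ring-fusion hydrogens) | CC1=C(CC[C@H]2[C@]3(C)CC[C@H](O)C(C)(C)O[C@H]3CC[C@]2(C)O)[C@@H]2[C@H](C[C@@H]1O)[C@@](C)(O)CCC2(C)C | intermediate
33 | N-(2-nitrophenylsulfonyl)hydrazine bonded through its sulfonylated nitrogen to C7′ (inverted; on the face of the ring D bonds) | CC1=C(CC[C@H]2[C@]3(C)CC[C@H](O)C(C)(C)O[C@H]3CC[C@]2(C)O)[C@@H]2[C@H](C[C@H]1N(N)S(=O)(=O)c4ccccc4[N+](=O)[O-])[C@@](C)(O)CCC2(C)C | intermediate
34 | C7′ allylic diazene (N=NH on the face of the ring D bonds) | CC1=C(CC[C@H]2[C@]3(C)CC[C@H](O)C(C)(C)O[C@H]3CC[C@]2(C)O)[C@@H]2[C@H](C[C@H]1N=N)[C@@](C)(O)CCC2(C)C | intermediate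
35 | 7′-deoxy alkene: C6′=C7′ double bond; 5′-H on the face of the ring D bonds; bridge on the face of the ring-fusion hydrogens | CC=1[C@H](CC[C@H]2[C@]3(C)CC[C@H](O)C(C)(C)O[C@H]3CC[C@]2(C)O)[C@@H]2[C@H](CC=1)[C@@](C)(O)CCC2(C)C | intermediate
36 | target | CC1=C(CC[C@H]2[C@]3(C)CC[C@H](O)C(C)(C)O[C@H]3CC[C@]2(C)O)[C@@H]2[C@H](C[C@H]1OO)[C@@](C)(O)CCC2(C)C | target

## Step count and least certain steps

Total: 25 steps. Longest linear sequence: 18 steps (steps 1–12, then 20–25); the decalin branch (steps 13–19) is 7 steps.

**Step 7 (key step).** The epoxonium ion may collapse by elimination or a 1,2-shift, or the allylsilane may be protodesilylated by adventitious acid, before the C5a–C6 bond forms; the allylsilane is only a moderate π-nucleophile and the bond is made at a tertiary centre. Fallback: set out from triflate 5 and install a more nucleophilic terminator. Substitution with the cuprate from tributylstannylmethyllithium and CuI should give the allylstannane ester F1. Reduction with i-Bu2AlH gives the allylic alcohol F2, and silylation gives the tert-butyldiphenylsilyl ether F3. Treatment of F3 with BF3·OEt2 at −78 °C should close the same two rings and return to the route at 11.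

**Step 25.** Abstraction of the wrong allylic hydrogen (from the C6′ methyl or from C8′, with oxygen going to C6′ in the latter case) is the likely failure. The half-chair that holds the C5′–H axial suffers allylic strain with the C6′ methyl, and simple 1-methylcyclohexenes favour the other two ene modes. Fallback: set out from alcohol 32, whose C7′ configuration is already the opposite of the target's. Selective sulfonylation (Ms2O, Et3N, −40 °C) gives the allylic methanesulfonate F5. SN2 displacement with inversion by 2-methoxyprop-2-yl hydroperoxide and CsOH in DMF gives the peroxyketal F6. Dilute acetic acid releases the hydroperoxide and returns to the route at 36.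

**Step 24.** Activation at the hindered C7′ carbinol may be slow relative to reaction at the C3 hydroxyl, or the alkoxyphosphonium ion may lose a proton to give a ring C diene. Fallback: set out from 32. Allylic oxidation with MnO2 gives the enone F7 and condensation with tosylhydrazide gives the tosylhydrazone F8. Reduction with catecholborane and NaOAc delivers hydride to C7′ from the face of the ring-fusion hydrogens, passes through the same diazene 34, and returns to the route at 35.

**Step 14.** Low conversion or poor facial discrimination is possible because the β-carbon of enone 19 is neopentyl and the catalyst was developed on unhindered cycloalkenones. Fallback: set out from 18 and 19 with EtAlCl2 in CH2Cl2 to obtain the racemic cis adduct, and separate the enantiomers by preparative chromatography on a chiral stationary phase. The unwanted enantiomer F9 is set aside and the other returns to the route at 20.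

**Step 19.** The allyl cation ion pair may lose a proton to a diene, or bromide may open the spiro-epoxide. Fallback: set out from 27 and separate the transposition from the halogenation. Ph3SiOReO3-catalysed 1,3-hydroxyl transposition gives the primary allylic alcohol F10, which ordinary Appel bromination (CBr4, PPh3) converts to the bromide, returning to the route at 28.

## Further compounds

F1 | step 7 | methyl (2Z)-5-[(2S,3S)-3-{2-[(2S)-3,3-dimethyloxiran-2-yl]ethyl}-3-methyloxiran-2-yl]-3-[(tributylstannyl)methyl]pent-2-enoate | COC(=O)/C=C(\C[Sn](CCCC)(CCCC)CCCC)CC[C@@H]1O[C@@]1(C)CC[C@@H]1OC1(C)C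
F2 | step 7 | (2Z)-5-[(2S,3S)-3-{2-[(2S)-3,3-dimethyloxiran-2-yl]ethyl}-3-methyloxiran-2-yl]-3-[(tributylstannyl)methyl]pent-2-en-1-ol | OC/C=C(\C[Sn](CCCC)(CCCC)CCCC)CC[C@@H]1O[C@@]1(C)CC[C@@H]1OC1(C)C
F3 | step 7 | tert-butyldiphenylsilyl ether of F2 | CC(C)(C)[Si](c1ccccc1)(c1ccccc1)OC/C=C(\C[Sn](CCCC)(CCCC)CCCC)/CC[C@@H]2O[C@@]2(C)CC[C@@H]3OC3(C)C
F5 | step 25 | C7′ methanesulfonate of alcohol 32 | CC1=C(CC[C@H]2[C@]3(C)CC[C@H](O)C(C)(C)O[C@H]3CC[C@]2(C)O)[C@@H]2[C@H](C[C@@H]1OS(C)(=O)=O)[C@@](C)(O)CCC2(C)C
F6 | step 25 | C7′ (2-methoxypropan-2-yl)peroxy derivative with the target configuration | CC1=C(CC[C@H]2[C@]3(C)CC[C@H](O)C(C)(C)O[C@H]3CC[C@]2(C)O)[C@@H]2[C@H](C[C@H]1OOC(C)(C)OC)[C@@](C)(O)CCC2(C)C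
F7 | step 24 | C7′ enone from alcohol 32 | CC1=C(CC[C@H]2[C@]3(C)CC[C@H](O)C(C)(C)O[C@H]3CC[C@]2(C)O)[C@@H]2[C@H](CC1=O)[C@@](C)(O)CCC2(C)C
F8 | step 24 | tosylhydrazone of enone F7 | CC1=C(CC[C@H]2[C@]3(C)CC[C@H](O)C(C)(C)O[C@H]3CC[C@]2(C)O)[C@@H]2[C@H](CC1=NNS(=O)(=O)c4ccc(C)cc4)[C@@](C)(O)CCC2(C)C
F9 | step 14 | enantiomer of adduct 20 | CC(C)[Si](C(C)C)(C(C)C)OC=1C[C@H]2[C@@H](CC=1)C(=O)CCC2(C)C
F10 | step 19 | primary allylic alcohol, 5-(hydroxymethyl) analogue of bromide 28 | CC1=C(CO)[C@@H]2[C@H](C[C@@H]1O[Si](C(C)C)(C(C)C)C(C)C)[C@@](C3)(O3)CCC2(C)C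
A1 | alternative 1 | 5-(2,4-dimethoxy-3-methylphenyl)-5-methylhexan-2-one | CC(=O)CCC(C)(C)c1ccc(OC)c(C)c1OC
A2 | alternative 1 | hexahydronaphthalenol bis(enol ether) | C[C@H]1C(OC)=C2[C@H](C=C1OC)[C@@](C)(O)CCC2(C)C
A3 | alternative 2 | (7Z,9E)-10-(tert-butyldimethylsilyloxy)-8-[(4-methoxybenzyloxy)methyl]-6,6,9-trimethyldeca-1,7,9-trien-3-one | C=CC(=O)CCC(C)(C)/C=C(COCc1ccc(OC)cc1)/C(C)=C/O[Si](C)(C)C(C)(C)C
A4 | alternative 2 | cis-fused bicyclic ketone silyl ether | CC1=C(COCc3ccc(OC)cc3)[C@@H]2[C@H](C[C@H]1O[Si](C)(C)C(C)(C)C)C(=O)CCC2(C)C
A5 | alternative 3 | 5-[4-(benzyloxymethyl)-3,5-dimethyl-3-(triethylsilyloxy)hex-5-enyl]-2,2-dimethylfuran-3(2H)-one | C=C(C)[C@H](COCc1ccccc1)[C@@](C)(O[Si](CC)(CC)CC)CCC1=CC(=O)C(C)(C)O1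
A6 | alternative 3 | tricyclic cyclobutane photoadduct | c1ccccc1COC[C@H]2[C@]3(C)C[C@H]4C(=O)C(C)(C)O[C@]43CC[C@]2(C)O[Si](CC)(CC)CC
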